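I had no constants for these flasks, but I had Sunday's readings.

in all of them: substrate 0.050 M
- Sunday's: free catalyst 30 mol%; temperature 125 °C; run made earlier
- south: free catalyst 15 mol%; temperature 125 °C; time 4.0 min
- east: free catalyst 15 mol%; temperature 100 °C; time 4.0 min
- north-east: free catalyst 15 mol%; at 125 °C until 50 s, from then on at 100 °C; time 4.0 min
Sunday's run (percent of the substrate charged)

| time / s | target / % | substrate / % |
|---|---|---|
| 10.0 | 76.1 | 11.2 |
| 12.0 | 77.3 | 5.8 |
| 30.0 | 71.7 | 0.6 |
| 80.0 | 65.9 | 1.5 |

(standard deviation of a reading: 1 percentage point)
- the analysis behind the earlier runs scatters by 1 percentage point, standard deviation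
- the earlier runs do not show what temperature does; that part of a forecast is a guess
- no earlier run changes the charge of free catalyst; that part of a forecast is a guess
- the flask that comes out highest in amount of target, in percent of the substrate charged, or "all alike" when all lie within 1.5 percentage points (south / east / north-east / all alike)
- target at the end, in percent of the substrate charged, south
- target at the end, in percent of the substrate charged, east
- target at the end, in percent of the substrate charged, north-east

On Sunday target fell 5.6 percentage points between 12.0 s and 30.0 s, then 5.8 points over the longer stretch to 80.0 s, so the fall was slowing. I read this as a reversible loss to something unseen, an equilibrium plateau. I kept the last reading, 65.9 %, as the holding level, the fraction of the charge that target keeps at 125 °C once that loss has levelled. I assumed that catalyst changes the speed and not the level. South has half of Sunday's loading, but even twice Sunday's 12.0 s is far shorter than 4.0 min. So I expected south to end near 65.9 %. North-east stays hot for 50 s, which at half Sunday's loading I counted as 25.0 s of Sunday's run, shorter than Sunday's 80.0 s, so I expected it to leave 125 °C above that level. What 100 °C does was a guess, and I set no number on it.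

The forecast gave 60 % for south, 71 % for east and 68 % for north-east, with east highest, saying of east: “Conversion still finishes, and decay is small”. The flasks gave 65.3 %, 61.8 % and 50.3 %, so south came out highest, and south stood near my level.

    target ⇌ isomer of the product (K = 1.70, k = 0.00280 /s, Ea = 117 kJ/mol, ΔH = −64.0 kJ/mol)
    catalyst intermediate → free catalyst + target (k = 2.50 /s, Ea = 89.0 kJ/mol)
    target → over-reaction product (k = 2.30 × 10⁻⁵ /s, Ea = 121 kJ/mol)
    substrate + free catalyst → catalyst intermediate (k = 4.60 /M/s, Ea = 60.0 kJ/mol)
    (constants at 100 °C)

North-east formed its target while hot and held 68.4 % at 0.833 min, above the holding level, with 30.4 % as isomer of the product. After the change to 100 °C, target kept passing to the isomer, reaching 50.3 % against 48.6 % at 4.00 min and 35.8 % after 40.0 min.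

Take the neighbour, north-east read at 6.0 min. The holding level was read at 125 °C, so it gives no number for this flask at 100 °C. Measured from 68.4 % at the change, the gap above 35.8 % shrank to 44.4 % of itself in 190 s. The same first-order shrinking gives 44.5 %, and the neighbour gave 44.5 %.

Readings and results were computed from invented constants; scatter was added.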